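**Retrosynthetic overview**
1. Ring C is closed last: the C11a–O11 bond of the (6aS,11aS)-pterocarpan 12 is cut to give the achiral 2'-hydroxyisoflav-3-ene 11. A chiral Brønsted acid closes this bond and sets C6a and C11a together.
2. 11 comes from the 3-arylcoumarin 9 by reducing the lactone C=O to CH2; both ester groups are removed in the same pot.
3. 9 is assembled from salicylaldehyde 8 and arylacetic acid 3 by a Perkin condensation, which builds ring B as the coumarin.
4. 8 comes from 2,4,6-trihydroxybenzaldehyde 4 and isoprene 6; a para-pivalate leaves only an ortho-OH able to close the dimethylchroman ring. Acid 3 comes from paeonol 1.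
5. Ring order: dimethylchroman ring, then ring B (as the coumarin), then ring C. Rings A and D are bought.

Assumption: the SMILES is read as the (6aS,11aS) cis-pterocarpan; the antipode of the chiral acid in step 6 that gives this enantiomer is fixed by a first small-scale run. Isoflavonoid numbering is used for 9–11 and pterocarpan numbering for 12.

**Route**

Step 1
Reactants: 1 paeonol (1-(2-hydroxy-4-methoxyphenyl)ethan-1-one)
Product: 3 (2-hydroxy-4-methoxyphenyl)acetic acid, via Kindler thiomorpholide 2 (not isolated)
Conditions: S8, morpholine, 130 °C; then 20% aq. NaOH, reflux; HCl to pH 2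
Reagents that add atoms: sodium hydroxide [Na+].[OH-] and water O (the two carboxyl oxygens of 3); sulfur S1SSSSSSS1 and morpholine C1COCCN1 (their atoms are held only in intermediate 2)
Why: Willgerodt–Kindler reaction, in which the aryl methyl ketone is thiated via its enamine and the oxidation level moves to the terminal carbon to give thioamide 2, which aqueous NaOH hydrolyses to the arylacetic acid; no stereocentre.

Step 2
Reactants: 4 2,4,6-trihydroxybenzaldehyde
Product: 5 4-formyl-3,5-dihydroxyphenyl pivalate
Conditions: PivCl (1.05 equiv), Et3N (1.1 equiv), THF, −40 to 0 °C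
Reagents that add atoms: pivaloyl chloride CC(C)(C)C(Cl)=O
Why: selective O-acylation, because the 4-OH para to the formyl group is the most acidic hydroxyl and the only one not hydrogen-bonded to the carbonyl, so the monophenoxide formed with one equivalent of Et3N is acylated there by the bulky acid chloride; no stereocentre.

Step 3
Reactants: 5 4-formyl-3,5-dihydroxyphenyl pivalate; 6 isoprene
Product: 8 8-formyl-7-hydroxy-2,2-dimethylchroman-5-yl pivalate, via C-prenyl phenol 7 (not isolated)
Conditions: isoprene (1.2 equiv), Amberlyst 15, THF–heptane, 65 °C, sealed tube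
Reagents that add atoms: none
Why: acid-catalysed Friedel–Crafts prenylation/cycloetherification (formal [3+3] chroman annulation), in which the prenyl cation alkylates one of the two equivalent positions between OPiv and OH and the tertiary cation from 7 can only be trapped by the adjacent free ortho-OH because the para-oxygen is blocked, which fixes the ring-fusion regiochemistry; no stereocentre.

Step 4
Reactants: 8 8-formyl-7-hydroxy-2,2-dimethylchroman-5-yl pivalate; 3 (2-hydroxy-4-methoxyphenyl)acetic acid
Product: 9 3-(2-acetoxy-4-methoxyphenyl)-7-pivaloyloxy-6'',6''-dimethyl-4'',5''-dihydropyrano[2'',3'':5,6]coumarin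
Conditions: Ac2O, Et3N, 110 °C
Reagents that add atoms: acetic anhydride CC(=O)OC(C)=O
Why: Perkin–Oglialoro coumarin synthesis, in which the mixed-anhydride enolate of 3 condenses with the aldehyde of 8 and the neighbouring 7-OH closes the lactone (ring B, alkene geometry fixed by the ring) while the ring D phenol is acetylated in the same pot; no stereocentre.

Step 5
Reactants: 9 the 3-arylcoumarin diester
Product: 11 7,2'-dihydroxy-4'-methoxy-6'',6''-dimethyl-4'',5''-dihydropyrano[2'',3'':5,6]isoflav-3-ene, via isoflavene diester 10 (not isolated)
Conditions: BH3·THF (2 equiv), THF, 0 °C to rt; then MeOH, K2CO3, 40 °C, argon; pH 7 phosphate buffer work-up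
Reagents that add atoms: none
Why: borane reduction of an aryl lactone carbonyl to CH2 (lactone-to-cyclic-ether reduction, which I believe is reported for 3-arylcoumarins) gives the 2H-chromene 10 while both phenols are still masked and not acid-labile, and base-catalysed methanolysis then removes the pivalate and acetate without acid; no stereocentre.

Step 6
Reactants: 11 the 2'-hydroxyisoflav-3-ene
Product: 12 (6aS,11aS)-3-hydroxy-9-methoxy-6'',6''-dimethyl-4'',5''-dihydropyrano[2'',3'':1,2]pterocarpan (target)
Conditions: TRIP [3,3'-bis(2,4,6-triisopropylphenyl)-1,1'-binaphthyl-2,2'-diyl hydrogen phosphate] (10 mol%, enantiomer that delivers the (6aS,11aS) product), 5 Å MS, toluene (0.02 M), −20 °C, argon; Et3N quench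
Reagents that add atoms: none
Why: Proposed new method: enantioselective Brønsted acid cycloisomerisation (intramolecular hydroalkoxylation) of a 2'-hydroxyisoflav-3-ene, in which the chiral phosphoric acid protonates C-3 of the very electron-rich alkene on one face to give a benzylic cation at C-4 (a protonated para-quinone methide, stabilised by the 7-OH and the two ortho ring oxygens) as a tight ion pair with the chiral phosphate, and the phosphate-bound 2'-OH then adds to C-4 on the opposite face because only the cis-fused dihydrofuran can form, so the C–H bond sets C6a and the C–O bond sets C11a (if protonation is reversible the ring closure becomes the selecting step, still inside the chiral ion pair); the closest known reactions are chiral phosphoric acid-catalysed additions to quinone methides generated in situ from hydroxystyrenes and confined-acid asymmetric intramolecular hydroalkoxylation of alkenols, neither shown on isoflavenes or for closing the pterocarpan ring.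

**Compound list**
1 | paeonol, 1-(2-hydroxy-4-methoxyphenyl)ethan-1-one | CC(=O)c1ccc(OC)cc1O | starting material
2 | 2-(2-hydroxy-4-methoxyphenyl)-1-(morpholin-4-yl)ethane-1-thione | COc1ccc(CC(=S)N2CCOCC2)c(O)c1 | intermediate
3 | (2-hydroxy-4-methoxyphenyl)acetic acid | COc1ccc(CC(=O)O)c(O)c1 | intermediate
4 | 2,4,6-trihydroxybenzaldehyde | O=Cc1c(O)cc(O)cc1O | starting material
5 | 4-formyl-3,5-dihydroxyphenyl pivalate | CC(C)(C)C(=O)Oc1cc(O)c(C=O)c(O)c1 | intermediate
6 | isoprene (2-methylbuta-1,3-diene) | C=CC(C)=C | starting material
7 | 4-formyl-3,5-dihydroxy-2-(3-methylbut-2-en-1-yl)phenyl pivalate | CC(C)=CCc1c(O)c(C=O)c(O)cc1OC(=O)C(C)(C)C | intermediate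
8 | 8-formyl-7-hydroxy-2,2-dimethylchroman-5-yl pivalate | CC1(C)CCc2c(OC(=O)C(C)(C)C)cc(O)c(C=O)c2O1 | intermediate
9 | 3-(2-acetoxy-4-methoxyphenyl)coumarin with 7-OPiv and a 2,2-dimethyl-dihydropyran ring fused at C5–C6 (pyran oxygen on C5) | CC(C)(C)C(=O)Oc1cc2OC(=O)C(c3ccc(OC)cc3OC(C)=O)=Cc2c2OC(C)(C)CCc12 | intermediate
10 | 7-O-pivaloyl-2'-O-acetyl derivative of isoflav-3-ene 11 | CC(C)(C)C(=O)Oc1cc2OCC(c3ccc(OC)cc3OC(C)=O)=Cc2c2OC(C)(C)CCc12 | intermediate
11 | 7,2'-dihydroxy-4'-methoxyisoflav-3-ene with a 2,2-dimethyl-dihydropyran ring fused at C5–C6 (pyran oxygen on C5) | Oc1cc2OCC(c3ccc(OC)cc3O)=Cc2c2OC(C)(C)CCc12 | intermediate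
12 | (6aS,11aS)-3-hydroxy-9-methoxypterocarpan with a 2,2-dimethyl-dihydropyran ring fused at C1–C2 (pyran oxygen on C1), cis ring fusion | COc1ccc2c(c1)O[C@@H]1c3c(cc(O)c4c3OC(C)(C)CC4)OC[C@H]21 | target

**Step count and risks**

Total step count: 6. Longest linear sequence: 5 steps (steps 2 to 6, from 4).

The three steps most likely to fail:

Step 6, the new ring closure, is the least certain. The acid may be too weak to protonate the alkene, the ee may be low, or the product may re-ionise and racemise. The fallback uses known chemistry and replaces asymmetric catalysis by racemic ring closure plus resolution. It sets out from 11: TsOH·H2O (5 mol%) in CH2Cl2 at 0 °C gives, by ordinary acid-catalysed addition of the phenol to the activated styrene, the racemic cis-pterocarpan F1. Preparative chiral SFC on an amylose tris(3,5-dimethylphenylcarbamate) column then separates 12 from its (6aR,11aR)-enantiomer F2, and the route is rejoined at 12. F1 also serves as the HPLC standard for measuring the ee of step 6.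

Step 5 may over-reduce (hydroboration of the new chromene double bond) or stop at a ring-opened diol. The fallback sets out from 9: LiAlH4 in THF at 0 °C reduces the lactone to the allylic alcohol and cleaves both aryl esters, giving the Z-allylic diol F3. An intramolecular Mitsunobu etherification (PPh3, DIAD, THF, 0 °C) then closes the six-membered ether through the ring A phenol, which the Z-alkene holds next to the CH2OH. This route avoids acid, which would carry the material on to racemic pterocarpan, and rejoins at 11.

Step 3 may be sluggish on the deactivated ring or take up a second isoprene on the remaining free position. The fallback sets out from 5: 3-methylbut-2-enal with ethylenediammonium diacetate (10 mol%) in toluene at 110 °C (Knoevenagel condensation then oxa-6π electrocyclisation) builds the 2H-chromene aldehyde F4 on the same ortho-OH. Hydrogenation of the chromene double bond (H2, 1 atm, Pd/C (palladium on carbon), EtOAc, rt, stopped after one equivalent of H2) rejoins the route at 8.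

**Further compounds**
F1 | step 6 | racemic cis-pterocarpan (1:1 mixture of 12 and F2) | COc1ccc2c(c1)O[C@@H]1c3c(cc(O)c4c3OC(C)(C)CC4)OC[C@H]21.COc1ccc2c(c1)O[C@H]1c3c(cc(O)c4c3OC(C)(C)CC4)OC[C@@H]21
F2 | step 6 | (6aR,11aR)-enantiomer of 12 | COc1ccc2c(c1)O[C@H]1c3c(cc(O)c4c3OC(C)(C)CC4)OC[C@@H]21
F3 | step 5 | (Z)-3-(5,7-dihydroxy-2,2-dimethylchroman-8-yl)-2-(2-hydroxy-4-methoxyphenyl)prop-2-en-1-ol | OC/C(c1ccc(OC)cc1O)=C\c1c(O)cc(O)c2CCC(C)(C)Oc12
F4 | step 3 | 8-formyl-7-hydroxy-2,2-dimethyl-2H-chromen-5-yl pivalate | CC1(C)C=Cc2c(OC(=O)C(C)(C)C)cc(O)c(C=O)c2O1
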